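**Retrosynthetic overview** (Stemona-type locants: ring A azepine N4/C5–C9/C9a; ring B pyrrole N4/C1/C2/C3/C9a; ring C C1/C12/C11/C10/C9/C9a; ring D lactone O/C11/C12/C13/C14; ring E pendant lactone C18–C21 on C3)
1. Ring E is cut last: C3–C(=O) Friedel–Crafts bond to (S)-methylsuccinic anhydride (C20 from the pool), C18 by catalyst-controlled ketone reduction.
2. Ring A is opened at N4–C5 (N-alkylation) and ring B by Paal–Knorr to a 1,4-keto aldehyde whose C2–C3 unit is an allyl group on C1.
3. Ring D is opened at C12–C13: a C13 radical, held as a mixed bromoacetal on O11, closes 5-exo onto the enone C1=C12 of ring C, and the C1 radical takes the allyl group in the same operation.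
4. Enabling feature: the O11-bearing C11 is the γ-carbon of the C9a(=O)–C1=C12 enone, so a two-atom tether from O11 can reach only C12 and only on the O11 face. C11 is bought and relays C10, C9 and C12; C13 is then set by convex-face protonation.
5. Order of ring formation: C (bought) → D (step 7) → B (step 10) → A (step 11) → E (step 14).

Key step: step 7

Assumption: compounds 1, 3 (0.5 M in THF) and 23 are taken as catalogue items, 1 and 23 in enantiopure form.

**Step 1**
Reactants: 1 (R)-4-(tert-butyldimethylsilyloxy)cyclohex-2-en-1-one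
Product: 2 (R)-4-(tert-butyldimethylsilyloxy)-2-iodocyclohex-2-en-1-one
Conditions: I2, K2CO3, DMAP (20 mol %), THF/H2O, rt
Reagents that add atoms: iodine, II
Why: Amine-catalysed α-iodination of a cyclic enone (addition, iodination, elimination) should give the 2-iodoenone without touching the C4 stereocenter.

**Step 2**
Reactants: 2 (R)-4-(tert-butyldimethylsilyloxy)-2-iodocyclohex-2-en-1-one; 3 4-chlorobutylzinc bromide
Product: 4 (R)-4-(tert-butyldimethylsilyloxy)-2-(4-chlorobutyl)cyclohex-2-en-1-one
Conditions: Pd2(dba)3 (2.5 mol %), P(2-furyl)3 (10 mol %), THF/NMP, rt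
Reagents that add atoms: 4-chlorobutylzinc bromide 3, ClCCCC[Zn]Br
Why: Negishi coupling of an α-iodoenone with a primary alkylzinc halide under zerovalent palladium catalysis should tolerate the C–Cl bond and the silyl ether.

**Step 3**
Reactants: 4 (R)-4-(tert-butyldimethylsilyloxy)-2-(4-chlorobutyl)cyclohex-2-en-1-one; 5 ethylmagnesium bromide
Product: 7 (2R,3R,4R)-4-(tert-butyldimethylsilyloxy)-2-(4-chlorobutyl)-3-ethylcyclohexan-1-one, via silyl enol ether 6 (not isolated)
Conditions: EtMgBr, CuBr·SMe2 (10 mol %), Me3SiCl, THF, −78 °C; then K2CO3 (cat.), MeOH, rt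
Reagents that add atoms: ethylmagnesium bromide 5, CC[Mg]Br
Why: Copper-catalysed conjugate addition enters anti to the C4 silyloxy group (sets the ethyl centre), and methanolysis of 6 with equilibration places the side chain trans to ethyl in the all-equatorial ketone, so both new centres are relayed from C4.

**Step 4**
Reactants: 7 (2R,3R,4R)-4-(tert-butyldimethylsilyloxy)-2-(4-chlorobutyl)-3-ethylcyclohexan-1-one
Product: 9 (4R,5R,6R)-4-(tert-butyldimethylsilyloxy)-6-(4-chlorobutyl)-5-ethylcyclohex-2-en-1-one, via kinetic silyl enol ether 8 (not isolated)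
Conditions: LDA, Me3SiCl, THF, −78 °C; then Pd(OAc)2 (1.05 equiv), MeCN, rt
Reagents that add atoms: none
Why: Kinetic deprotonation at the unsubstituted α-carbon followed by Saegusa–Ito oxidation with divalent palladium should transpose the enone so that the oxygen-bearing carbon becomes its γ-position.

**Step 5**
Reactants: 9 (4R,5R,6R)-4-(tert-butyldimethylsilyloxy)-6-(4-chlorobutyl)-5-ethylcyclohex-2-en-1-one
Product: 10 (4R,5R,6R)-6-(4-chlorobutyl)-5-ethyl-4-hydroxycyclohex-2-en-1-one
Conditions: HF·pyridine, THF, 0 °C → rt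
Reagents that add atoms: none
Why: Fluoride cleavage of the silyl ether under buffered acidic conditions should free the γ-hydroxyl without elimination or epimerisation.

**Step 6**
Reactants: 10 (4R,5R,6R)-6-(4-chlorobutyl)-5-ethyl-4-hydroxycyclohex-2-en-1-one; 11 ethyl 1-propenyl ether
Product: 12 (4R,5R,6R)-4-(2-bromo-1-ethoxypropoxy)-6-(4-chlorobutyl)-5-ethylcyclohex-2-en-1-one (diastereomer mixture in the acetal side chain)
Conditions: NBS, CH2Cl2, −40 → 0 °C
Reagents that add atoms: ethyl 1-propenyl ether 11, CC=COCC; N-bromosuccinimide, O=C1CCC(=O)N1Br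
Why: Ueno–Stork bromoacetalisation: NBS brominates only the electron-rich enol ether and the alcohol captures the oxocarbenium ion, the two side-chain centres being formed as mixtures that are later destroyed (C–Br) or oxidised (acetal carbon).

**Step 7**
Reactants: 12 (4R,5R,6R)-4-(2-bromo-1-ethoxypropoxy)-6-(4-chlorobutyl)-5-ethylcyclohex-2-en-1-one; 13 allyltributylstannane
Product: 14 (3aR,4R,6R,7R,7aS)-4-allyl-6-(4-chlorobutyl)-2-ethoxy-7-ethyl-3-methylhexahydrobenzofuran-5(4H)-one (epimers at C2 and C3)
Conditions: allylSnBu3 (3 equiv), AIBN (0.2 equiv), benzene (0.05 M), 80 °C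
Reagents that add atoms: allyltributylstannane 13, C=CC[Sn](CCCC)(CCCC)CCCC
Why: The tributyltin radical abstracts bromine (not the primary chlorine) to give a nucleophilic secondary radical at C13, which adds 5-exo-trig to the enone β-carbon C12 and closes ring D as its lactol ether; the electrophilic α-keto radical so formed at C1 adds to allyltributylstannane and expels Bu3Sn•, which carries the chain. The closest known reaction types are the Ueno–Stork bromoacetal cyclization and the Keck radical allylation, joined as in radical cyclization–trapping cascades. C12 is set by the tether: the O–CH(OEt) link from O11 can reach C12 only on the face of O11, so the C/D fusion is cis and relayed from C11. The allyl group should enter C1 anti to the new C12–C13 bond (this centre later becomes pyrrole sp2), while C13 and the acetal carbon form without reliable control and are settled in step 12 and step 8. The step needs ring closure before allyl transfer, which is secured by the fast, polarity-matched attack of an alkyl radical on an enone against its slow reaction with the stannane. It also needs allylation rather than reduction of the C1 radical, which is secured by the absence of a tin hydride and the polarity match of an α-keto radical with the electron-rich stannane.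

**Step 8**
Reactants: 14 (3aR,4R,6R,7R,7aS)-4-allyl-6-(4-chlorobutyl)-2-ethoxy-7-ethyl-3-methylhexahydrobenzofuran-5(4H)-one
Product: 16 (3aS,4R,6R,7R,7aS)-4-allyl-6-(4-chlorobutyl)-7-ethyl-3-methyl-3a,6,7,7a-tetrahydrobenzofuran-2,5(3H,4H)-dione (C3 epimers), via lactol 15 (not isolated)
Conditions: CrO3, H2SO4, H2O, acetone, 0 °C
Reagents that add atoms: water, O
Why: Jones oxidation hydrolyses the mixed acetal to lactol 15 and oxidises it to the γ-lactone, the usual close of an Ueno–Stork sequence, while ketone, terminal alkene and alkyl chloride are inert.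

**Step 9**
Reactants: 16 (3aS,4R,6R,7R,7aS)-4-allyl-6-(4-chlorobutyl)-7-ethyl-3-methyl-3a,6,7,7a-tetrahydrobenzofuran-2,5(3H,4H)-dione
Product: 18 2-[(3aS,4R,6R,7R,7aS)-6-(4-chlorobutyl)-7-ethyl-3-methyl-2,5-dioxooctahydrobenzofuran-4-yl]acetaldehyde (C3 epimers), via ozonide 17 (not isolated)
Conditions: O3, CH2Cl2, −78 °C; then PPh3, −78 °C → rt
Reagents that add atoms: ozone, [O-][O+]=O
Why: Ozonolysis with reductive work-up should cleave the terminal alkene to the aldehyde and complete the 1,4-keto aldehyde.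

**Step 10**
Reactants: 18 2-[(3aS,4R,6R,7R,7aS)-6-(4-chlorobutyl)-7-ethyl-3-methyl-2,5-dioxooctahydrobenzofuran-4-yl]acetaldehyde
Product: 19 (4R,5S,6R,7R)-7-(4-chlorobutyl)-6-ethyl-4,5,6,7-tetrahydro-1H-indole carrying ring D as a cis-fused γ-lactone (O on C5; CH(CH3)–C(=O) on C4; α-methyl epimers)
Conditions: NH4OAc, MeOH, rt
Reagents that add atoms: ammonium acetate, CC(=O)[O-].[NH4+]
Why: Paal–Knorr condensation of the 1,4-keto aldehyde with ammonia should form ring B under nearly neutral conditions, with C9 already in its thermodynamically preferred trans arrangement.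

**Step 11**
Reactants: 19 NH-pyrrole lactone
Product: 20 (9R,10R,11S,12R)-tetracyclic pyrrole lactone (rings A–D of the target with H on C3; C13 epimers)
Conditions: NaH, NaI (cat.), DMF, 0 °C → rt
Reagents that add atoms: none
Why: Intramolecular N-alkylation of the pyrrolide by the primary chloride (7-exo-tet) should close ring A, and any base-induced epimerisation at C13 is harmless because C13 is set in step 12.

**Step 12**
Reactants: 20 (9R,10R,11S,12R)-tetracyclic pyrrole lactone (C13 epimers)
Product: 22 (9R,10R,11S,12R,13R)-tetracyclic pyrrole lactone, via lithium enolate 21 (not isolated)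
Conditions: LDA, THF, −78 °C; then 2,6-di-tert-butyl-4-methylphenol, THF, −78 °C
Reagents that add atoms: none
Why: Kinetic protonation of the lactone enolate: the bulky proton donor should approach planar C13 on the convex face of the cis-fused C/D system (anti to pyrrole C1), so both epimers of 20 converge on the one with methyl on the concave face (H11, H12 and H13 all cis).

**Step 13**
Reactants: 22 (9R,10R,11S,12R,13R)-tetracyclic pyrrole lactone; 23 (S)-methylsuccinic anhydride
Product: 24 (S)-2-methyl-4-oxo-4-[C3 of the tetracycle 22]butanoic acid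
Conditions: AlCl3, CH2Cl2, 0 °C; cold 1 M HCl work-up
Reagents that add atoms: (S)-methylsuccinic anhydride 23, C[C@H]1CC(=O)OC1=O
Why: Friedel–Crafts acylation should occur at the only free pyrrole α-position (C3), the anhydride opening at its less hindered carbonyl (remote from methyl) so that the pool-derived C20 centre ends up next to the free acid.

**Step 14**
Reactants: 24 keto acid
Product: 26 target CNP0232452.4 (9R,10R,11S,12R,13R,18R,20S), via hydroxy acid 25 (not isolated)
Conditions: RuCl[(R,R)-TsDPEN](p-cymene) (2 mol %), HCO2Na, H2O/MeOH, 40 °C; pH 6 extraction; then DIC, DMAP (cat.), CH2Cl2, 0 °C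
Reagents that add atoms: none
Why: Noyori–Ikariya asymmetric transfer hydrogenation should reduce the aryl-type ketone under catalyst control (the (R,R)-ligand gives the (R)-carbinol at C18), and carbodiimide activation of the acid closes ring E by acyl substitution with retention at C18.

**Compound list**
1 | (R)-4-(tert-butyldimethylsilyloxy)cyclohex-2-en-1-one | O=C1C=C[C@H](O[Si](C)(C)C(C)(C)C)CC1 | starting material
2 | (R)-4-(tert-butyldimethylsilyloxy)-2-iodocyclohex-2-en-1-one | O=C1C(I)=C[C@H](O[Si](C)(C)C(C)(C)C)CC1 | intermediate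
3 | 4-chlorobutylzinc bromide | ClCCCC[Zn]Br | starting material
4 | (R)-4-(tert-butyldimethylsilyloxy)-2-(4-chlorobutyl)cyclohex-2-en-1-one | O=C1C(CCCCCl)=C[C@H](O[Si](C)(C)C(C)(C)C)CC1 | intermediate
5 | ethylmagnesium bromide | CC[Mg]Br | starting material
6 | (3R,4R)-4-(tert-butyldimethylsilyloxy)-2-(4-chlorobutyl)-3-ethyl-1-(trimethylsilyloxy)cyclohex-1-ene | C[Si](C)(C)OC1=C(CCCCCl)[C@@H](CC)[C@H](O[Si](C)(C)C(C)(C)C)CC1 | intermediate
7 | (2R,3R,4R)-4-(tert-butyldimethylsilyloxy)-2-(4-chlorobutyl)-3-ethylcyclohexan-1-one | O=C1[C@H](CCCCCl)[C@@H](CC)[C@H](O[Si](C)(C)C(C)(C)C)CC1 | intermediate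
8 | (4R,5R,6R)-4-(tert-butyldimethylsilyloxy)-6-(4-chlorobutyl)-5-ethyl-1-(trimethylsilyloxy)cyclohex-1-ene | C[Si](C)(C)OC1=CC[C@@H](O[Si](C)(C)C(C)(C)C)[C@H](CC)[C@H]1CCCCCl | intermediate
9 | (4R,5R,6R)-4-(tert-butyldimethylsilyloxy)-6-(4-chlorobutyl)-5-ethylcyclohex-2-en-1-one | O=C1C=C[C@@H](O[Si](C)(C)C(C)(C)C)[C@H](CC)[C@H]1CCCCCl | intermediate
10 | (4R,5R,6R)-6-(4-chlorobutyl)-5-ethyl-4-hydroxycyclohex-2-en-1-one | O=C1C=C[C@@H](O)[C@H](CC)[C@H]1CCCCCl | intermediate
11 | ethyl 1-propenyl ether (cis/trans mixture) | CC=COCC | starting material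
12 | (4R,5R,6R)-4-(2-bromo-1-ethoxypropoxy)-6-(4-chlorobutyl)-5-ethylcyclohex-2-en-1-one (side-chain diastereomers) | O=C1C=C[C@@H](OC(OCC)C(C)Br)[C@H](CC)[C@H]1CCCCCl | intermediate
13 | allyltributylstannane | C=CC[Sn](CCCC)(CCCC)CCCC | starting material
14 | (3aR,4R,6R,7R,7aS)-4-allyl-6-(4-chlorobutyl)-2-ethoxy-7-ethyl-3-methylhexahydrobenzofuran-5(4H)-one (C2, C3 epimers) | C=CC[C@H]1C(=O)[C@H](CCCCCl)[C@@H](CC)[C@@H]2OC(OCC)C(C)[C@H]12 | intermediate
15 | lactol, the 2-hydroxy analogue of 14 | C=CC[C@H]1C(=O)[C@H](CCCCCl)[C@@H](CC)[C@@H]2OC(O)C(C)[C@H]12 | intermediate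
16 | (3aS,4R,6R,7R,7aS)-4-allyl-6-(4-chlorobutyl)-7-ethyl-3-methyl-3a,6,7,7a-tetrahydrobenzofuran-2,5(3H,4H)-dione (C3 epimers) | C=CC[C@H]1C(=O)[C@H](CCCCCl)[C@@H](CC)[C@@H]2OC(=O)C(C)[C@H]12 | intermediate
17 | ozonide of 16 (1,2,4-trioxolan-3-ylmethyl group on C4) | O1OCOC1C[C@H]2C(=O)[C@H](CCCCCl)[C@@H](CC)[C@@H]3OC(=O)C(C)[C@H]23 | intermediate
18 | 2-[(3aS,4R,6R,7R,7aS)-6-(4-chlorobutyl)-7-ethyl-3-methyl-2,5-dioxooctahydrobenzofuran-4-yl]acetaldehyde (C3 epimers) | O=CC[C@H]1C(=O)[C@H](CCCCCl)[C@@H](CC)[C@@H]2OC(=O)C(C)[C@H]12 | intermediate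
19 | (4R,5S,6R,7R)-7-(4-chlorobutyl)-6-ethyl-4,5,6,7-tetrahydro-1H-indole with cis-fused α-methyl-γ-lactone across C4/C5 (α-methyl epimers) | CC[C@H]1[C@@H]2OC(=O)C(C)[C@@H]2c2cc[nH]c2[C@@H]1CCCCCl | intermediate
20 | (9R,10R,11S,12R)-tetracyclic pyrrole lactone, rings A–D (C13 epimers) | CC[C@H]1[C@@H]2OC(=O)C(C)[C@@H]2c2ccn3c2[C@@H]1CCCC3 | intermediate
21 | lithium enolate of 20 (C13=C14) | CC[C@H]1[C@@H]2OC(O[Li])=C(C)[C@@H]2c2ccn3c2[C@@H]1CCCC3 | intermediate
22 | (9R,10R,11S,12R,13R)-tetracyclic pyrrole lactone, rings A–D | CC[C@H]1[C@@H]2OC(=O)[C@H](C)[C@@H]2c2ccn3c2[C@@H]1CCCC3 | intermediate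
23 | (S)-methylsuccinic anhydride | C[C@H]1CC(=O)OC1=O | starting material
24 | (S)-2-methyl-4-oxo-4-(C3-pyrrolyl of 22)butanoic acid | CC[C@H]1[C@@H]2OC(=O)[C@H](C)[C@@H]2c2cc(C(=O)C[C@H](C)C(=O)O)n3c2[C@@H]1CCCC3 | intermediate
25 | (2S,4R)-4-hydroxy-2-methyl-4-(C3-pyrrolyl of 22)butanoic acid | CC[C@H]1[C@@H]2OC(=O)[C@H](C)[C@@H]2c2cc([C@H](O)C[C@H](C)C(=O)O)n3c2[C@@H]1CCCC3 | intermediate
26 | CNP0232452.4 (9R,10R,11S,12R,13R,18R,20S) | CC[C@H]1[C@@H]2OC(=O)[C@H](C)[C@@H]2c2cc([C@H]3C[C@H](C)C(=O)O3)n3c2[C@@H]1CCCC3 | target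

**Step count and risks**
Total steps: 14. Longest linear sequence: 14 (from compound 1).

Steps most likely to fail:

- **Step 7.** Capture of the C1 radical by the stannane may be inefficient (oligomerisation), or allyl transfer may precede ring closure. The two C–C bonds would then be made in separate events. Bromoacetal 12 is cyclised reductively (Bu3SnH added slowly, AIBN, benzene, 80 °C) to the de-allyl bicyclic acetal F1. Jones oxidation through lactol F2 gives keto lactone F3. LiHMDS (THF, −78 °C) deprotonates the unsubstituted α-carbon C1 to lithium enolate F4, and allyl iodide alkylates it anti to the ring D bond. This returns to the route at compound 16.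

- **Step 12.** Protonation of the enolate may show poor facial selectivity. Hydrogen would then be delivered to C13 as an atom instead of a proton. Compound 20 is taken through enolate 21 (LDA, THF/HMPA, −78 °C) and diphenyl diselenide to the α-phenylselanyl lactone F5. Homolysis of the C–Se bond (Bu3SnH, Et3B/air, toluene, −78 °C) gives the planar α-lactonyl radical, which should take hydrogen from the bulky stannane on the convex face. This returns to the route at compound 22.

- **Step 14.** Hydride transfer to the electron-rich acylpyrrole may be slow, or C18 may lose configuration through ionisation of the pyrrolylcarbinol in the aqueous medium. The carbonyl would then be activated as a Lewis acid complex and ring E closed by transesterification. Keto acid 24 is esterified (MeI, K2CO3, DMF) to the methyl ester F6. Reduction with BH3·SMe2 and (S)-2-methyl-CBS-oxazaborolidine (10 mol %, THF, −20 °C) gives the hydroxy ester F7, which lactonises with loss of methanol (DBU cat., toluene, rt). This arrives at the target 26.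

**Further compounds**
F1 | step 7 | de-allyl analogue of acetal 14 (C4 unsubstituted; C2, C3 epimers) | C1C(=O)[C@H](CCCCCl)[C@@H](CC)[C@@H]2OC(OCC)C(C)[C@H]12
F2 | step 7 | lactol from F1 (2-hydroxy) | C1C(=O)[C@H](CCCCCl)[C@@H](CC)[C@@H]2OC(O)C(C)[C@H]12
F3 | step 7 | de-allyl analogue of keto lactone 16 (C3 epimers) | C1C(=O)[C@H](CCCCCl)[C@@H](CC)[C@@H]2OC(=O)C(C)[C@H]12
F4 | step 7 | lithium enolate of F3 (C4=C5) | C1=C(O[Li])[C@H](CCCCCl)[C@@H](CC)[C@@H]2OC(=O)C(C)[C@H]12
F5 | step 12 | 13-phenylselanyl derivative of lactone 20 (C13 epimers) | CC[C@H]1[C@@H]2OC(=O)C(C)([Se]c3ccccc3)[C@@H]2c2ccn3c2[C@@H]1CCCC3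
F6 | step 14 | methyl ester of keto acid 24 | CC[C@H]1[C@@H]2OC(=O)[C@H](C)[C@@H]2c2cc(C(=O)C[C@H](C)C(=O)OC)n3c2[C@@H]1CCCC3
F7 | step 14 | methyl (2S,4R)-4-hydroxy-2-methyl-4-(C3-pyrrolyl of 22)butanoate | CC[C@H]1[C@@H]2OC(=O)[C@H](C)[C@@H]2c2cc([C@H](O)C[C@H](C)C(=O)OC)n3c2[C@@H]1CCCC3
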